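The flavone is cut between C2 of the pyranone ring C and C1′ of resorcinol ring B. Ring A is fully substituted, so C2–H, flanked by ring oxygen O1 and the 3-methoxy group, is the only sp2 C–H of the chromone half and its most acidic site, while C1′ is the carbon ortho/para to the two ring-B oxygens that bromine marks in 4-bromoresorcinol. A one-pot regiospecific C2–H zincation of 3,5,6,7,8-pentamethoxychromone and Negishi coupling with 2,4-bis(benzyloxy)bromobenzene joins the halves; a single BCl3 operation then frees all three phenols. The chromone arises in two steps from pentamethoxybenzene.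

Key step: step 4

Remark: the target has no stereocentre, and the C2–C1′ axis (flanked only by 3-OMe and 2′-OH) rotates freely, so the compound is achiral and no stereocontrol is required.
Remark: pentamethoxybenzene, methoxyacetyl chloride, 4-bromoresorcinol and TMPZnCl·LiCl solution are taken as catalogue items.

Step 1
Reactants: 1 pentamethoxybenzene
Product: 2 1-(2-hydroxy-3,4,5,6-tetramethoxyphenyl)-2-methoxyethan-1-one
Conditions: MeOCH2COCl (1.2 equiv), AlCl3 (2.5 equiv), CH2Cl2, 0 °C to rt; ice/aq. HCl work-up
Reagents that add atoms: methoxyacetyl chloride, COCC(Cl)=O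
Why: Friedel–Crafts acylation at the only free position of the electron-rich, symmetric arene, followed in the same pot by AlCl3-chelate-directed cleavage of one of the two equivalent ortho-methoxy groups, should give a single ortho-hydroxy ketone, the symmetry of 1 removing any regiochemical choice.

Step 2
Reactants: 2 1-(2-hydroxy-3,4,5,6-tetramethoxyphenyl)-2-methoxyethan-1-one
Product: 4 3,5,6,7,8-pentamethoxy-4H-chromen-4-one, via enaminone 3 (not isolated)
Conditions: DMF-DMA (3 equiv), toluene, 100 °C; evaporate; then AcOH, 80 °C
Reagents that add atoms: N,N-dimethylformamide dimethyl acetal, COC(OC)N(C)C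
Why: Enaminone chromone synthesis: the α-methylene condenses with DMF-DMA to enaminone 3, whose chelated phenol adds to the β-carbon and expels dimethylamine under acid (addition–elimination), leaving C2 as an unsubstituted CH.

Step 3
Reactants: 5 4-bromoresorcinol (4-bromobenzene-1,3-diol)
Product: 6 2,4-bis(benzyloxy)-1-bromobenzene
Conditions: BnBr (2.3 equiv), K2CO3 (3 equiv), DMF, 50 °C
Reagents that add atoms: benzyl bromide, BrCc1ccccc1
Why: Williamson ether synthesis on both phenols masks the acidic OH groups for the organozinc coupling with groups that the final BCl3 step removes.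

Step 4
Reactants: 4 3,5,6,7,8-pentamethoxy-4H-chromen-4-one; 6 2,4-bis(benzyloxy)-1-bromobenzene
Product: 8 2-[2,4-bis(benzyloxy)phenyl]-3,5,6,7,8-pentamethoxy-4H-chromen-4-one, via chromon-2-ylzinc chloride 7 (not isolated)
Conditions: TMPZnCl·LiCl (1.3 equiv), THF, 25 °C; then 6, Pd(OAc)2 (2 mol %), SPhos (4 mol %), 50 °C
Reagents that add atoms: none
Why: The hindered amide base TMPZnCl·LiCl removes the C2 proton of 4, which is acidified by the adjacent ring oxygen O1, the 3-methoxy oxygen and the vinylogous C4 carbonyl, to give the C2-zinc species 7; Pd(0)/SPhos then inserts into the C–Br bond of 6, and zinc-to-palladium transmetalation and reductive elimination forge the C2–C1′ bond. The closest known reaction type is the deprotonative C2-zincation of chromones with TMP–zinc amides followed by Negishi cross-coupling with aryl halides to give flavones. No ring is closed and no stereocentre is created, and the new aryl–pyranone axis carries only two ortho substituents (3-OMe and 2′-OBn), so it rotates freely. The step needs site selectivity in the metalation and chemoselectivity towards the C4 carbonyl: the former is secured because ring A of 4 bears no hydrogen, so C2–H is the only sp2 C–H of the chromone, the latter by the low nucleophilicity of the TMP amide and of the carbon–zinc bond. The position on ring B is fixed by the bromine of 6, which sits ortho and para to the two benzyloxy groups.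

Step 5
Reactants: 8 2-[2,4-bis(benzyloxy)phenyl]-3,5,6,7,8-pentamethoxy-4H-chromen-4-one
Product: 9 5,2′,4′-trihydroxy-3,6,7,8-tetramethoxyflavone
Conditions: BCl3 (6 equiv), pentamethylbenzene (5 equiv), CH2Cl2, −78 °C to 0 °C; MeOH, then aq. HCl work-up
Reagents that add atoms: none
Why: Lewis-acid ether cleavage: BCl3 with pentamethylbenzene as benzyl-cation scavenger removes both benzyl ethers at low temperature and, on warming, the 5-methoxy group alone through the six-membered boron chelate with the C4 carbonyl (chelation-controlled peri-demethylation), while the 3-, 6-, 7- and 8-methoxy groups stay.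

Compound list
1 | pentamethoxybenzene | COc1cc(OC)c(OC)c(OC)c1OC | starting material
2 | 1-(2-hydroxy-3,4,5,6-tetramethoxyphenyl)-2-methoxyethan-1-one | COCC(=O)c1c(O)c(OC)c(OC)c(OC)c1OC | intermediate
3 | (Z)-3-(dimethylamino)-1-(2-hydroxy-3,4,5,6-tetramethoxyphenyl)-2-methoxyprop-2-en-1-one (enaminone) | CN(C)/C=C(\OC)C(=O)c1c(O)c(OC)c(OC)c(OC)c1OC | intermediate (not isolated)
4 | 3,5,6,7,8-pentamethoxy-4H-chromen-4-one | COc1coc2c(OC)c(OC)c(OC)c(OC)c2c1=O | intermediate
5 | 4-bromoresorcinol (4-bromobenzene-1,3-diol) | Oc1ccc(Br)c(O)c1 | starting material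
6 | 2,4-bis(benzyloxy)-1-bromobenzene | Brc1ccc(OCc2ccccc2)cc1OCc1ccccc1 | intermediate
7 | (3,5,6,7,8-pentamethoxy-4-oxo-4H-chromen-2-yl)zinc chloride (LiCl complex) | COc1c([Zn]Cl)oc2c(OC)c(OC)c(OC)c(OC)c2c1=O | intermediate (not isolated)
8 | 2-[2,4-bis(benzyloxy)phenyl]-3,5,6,7,8-pentamethoxy-4H-chromen-4-one | COc1c(-c2ccc(OCc3ccccc3)cc2OCc2ccccc2)oc2c(OC)c(OC)c(OC)c(OC)c2c1=O | intermediate
9 | 5,2′,4′-trihydroxy-3,6,7,8-tetramethoxyflavone | COc1c(OC)c(O)c2c(=O)c(OC)c(-c3ccc(O)cc3O)oc2c1OC | target

Total step count: 5. Longest linear sequence: 4 steps (1 → 2 → 4 → 8 → 9; step 3 is the one-step side branch).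

Steps most likely to fail

First, step 4 (key step). The deprotonation may stay incomplete, the amide may add to C2 and open the pyranone ring, or the zinc species may be protonated before the slow oxidative addition into the electron-rich ortho-alkoxy aryl bromide. The fallback forms the same C2–C1′ bond by conjugate addition instead of metalation and sets out from 6 and 4. Bromine–lithium exchange on 6 (n-BuLi, THF, −78 °C), B(OiPr)3 and acidic hydrolysis should give [2,4-bis(benzyloxy)phenyl]boronic acid F1. Rh(I)-catalysed 1,4-addition of F1 to chromone 4 ([Rh(cod)OH]2 cat., dioxane/H2O, 80 °C) should give racemic 2-[2,4-bis(benzyloxy)phenyl]-3,5,6,7,8-pentamethoxychroman-4-one F2 as a diastereomer mixture. Dehydrogenation with DDQ (dioxane, 100 °C) erases both stereocentres and comes back to the route at 8.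

Second, step 5. Further methyl groups may be lost (3-OMe through a 2′-O–boron chelate, or the crowded 6-/8-OMe), or the liberated benzyl cation may C-benzylate ring B. The fallback separates the two deprotections and sets out from 8. Hydrogenolysis (H2, Pd/C, EtOAc–THF, rt) should give 2-(2,4-dihydroxyphenyl)-3,5,6,7,8-pentamethoxy-4H-chromen-4-one F3. Chelation-controlled 5-O-demethylation with AlCl3 in MeCN (rt to 50 °C, then dilute HCl) comes back to the route at 9.

Third, step 1. The α-methoxy acylium ion may lose CO and then methoxymethylate the arene, and excess Lewis acid may cleave a second ortho-methoxy group. The fallback replaces the electrophilic acylation by an anionic one and sets out from 1. Directed ortho-lithiation of the single aryl C–H between two methoxy groups (n-BuLi, TMEDA, THF, 0 °C) and quenching with N-methoxy-N-methyl-2-methoxyacetamide should give 2-methoxy-1-(2,3,4,5,6-pentamethoxyphenyl)ethan-1-one F4. BCl3 (1.1 equiv, CH2Cl2, −78 °C to 0 °C) should then cleave one of the two equivalent ortho-methoxy groups through the carbonyl chelate and come back to the route at 2.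

Further compounds
F1 | step 4 | [2,4-bis(benzyloxy)phenyl]boronic acid | OB(O)c1ccc(OCc2ccccc2)cc1OCc1ccccc1
F2 | step 4 | 2-[2,4-bis(benzyloxy)phenyl]-3,5,6,7,8-pentamethoxychroman-4-one (racemic, mixture of cis and trans) | COC1C(c2ccc(OCc3ccccc3)cc2OCc2ccccc2)Oc2c(OC)c(OC)c(OC)c(OC)c2C1=O
F3 | step 5 | 2-(2,4-dihydroxyphenyl)-3,5,6,7,8-pentamethoxy-4H-chromen-4-one | COc1c(-c2ccc(O)cc2O)oc2c(OC)c(OC)c(OC)c(OC)c2c1=O
F4 | step 1 | 2-methoxy-1-(2,3,4,5,6-pentamethoxyphenyl)ethan-1-one | COCC(=O)c1c(OC)c(OC)c(OC)c(OC)c1OC
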